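The constants of these steps were hidden when the meeting opened, so the chair asked for an argument from the two earlier runs.

| flask | substrate | remark | time |
|---|---|---|---|
| dawn | 0.019 M | run made earlier |  |
| winter | 0.044 M | run made earlier |  |
| flask | 0.029 M |  | 12 min |

| run | time / min | side product / % | target / % | substrate / % |
|---|---|---|---|---|
| dawn | 0.500 | 30.0 | 0 | 24.4 |
| dawn | 1.33 | 75.1 | 0 | 3.4 |
| dawn | 3.00 | 88.4 | 1.5 | 1.0 |
| dawn | 8.00 | 88.1 | 2.0 | 0.3 |
| winter | 2.00 | 82.9 | 0 | 0 |
| winter | 4.00 | 86.2 | 0.6 | 0 |
| winter | 5.00 | 88.5 | 0 | 1.2 |
| winter | 8.00 | 90.0 | 1.0 | 0 |

(scatter of a reading: 1 percentage point)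

- the analysis behind the earlier runs scatters by 1 percentage point, standard deviation
- steps under discussion: substrate -> intermediate B; substrate -> intermediate A; substrate -> target; intermediate C <-> intermediate D; intermediate B -> side product; intermediate A -> intermediate C; intermediate B -> decomposed reagent; intermediate D <-> intermediate B; target -> over-reaction product

- share of side product in side product plus target at 4.0 s
- share of side product in side product plus target at 50 s
- share of side product in side product plus target at 12 min

I argued from the balance of substrate, the limiting reagent. At 8.00 min, the dawn run lacks 9.60 % of its charge, and at 8.00 min the winter run lacks 9.00 %. Each figure sums three readings, so it carries a scatter of 1.7 percentage points. The two differ by 0.6 points, less than that scatter, although the charges differ. I therefore took their mean, 9.30 %, as the unaccounted share: the part of the charge found late as neither substrate, target nor side product.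

My rule for a late flask, with substrate counted as nil and the unaccounted share held at that mean, was this: the share of side product is one minus target divided by the charge less the unaccounted share. With a read target of 1.50 %, I put the flask at 98.3 % for 12 min. I offered no figure for the early times.

The forecaster reported 82 %, 98 % and 98.7 %. The forecaster said that target “sits near the noise” and took about 1.2 % of it, less than my figure, so the late forecast stood above mine.

The flask gives 88.5 %, 98.6 % and 99.1 %.

    substrate → intermediate B (k = 2.70 min⁻¹)
    substrate → intermediate A (k = 0.0670 min⁻¹)
    substrate → target (k = 0.0230 min⁻¹)
    intermediate C ⇌ intermediate D (K = 0.280, k = 0.0720 min⁻¹)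
    intermediate B → side product (k = 2.00 min⁻¹)
    intermediate A → intermediate C (k = 0.0180 min⁻¹)
    intermediate B → decomposed reagent (k = 0.130 min⁻¹)
    intermediate D ⇌ intermediate B (K = 0.680, k = 0.0380 min⁻¹)
    target → over-reaction product (k = 1.80 × 10⁻⁴ min⁻¹)

In the flask at 12.0 min, intermediate B goes to side product 15 times as fast as to decomposed reagent. The flask then holds 88.9 % of side product and 5.78 % of decomposed reagent, within 10.3 % standing outside side product and target. The read unaccounted share, with the flask's target of 0.823 %, gives 99.1 %. The neighbour flask, at 0.017 M of substrate, has 10.3 % outside those two and a share of 99.1 %.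

The earlier runs and the new flask come from a simulation for an exercise; the scatter is artificial.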